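# Proposed total synthesis of (3S)-6,2'-dihydroxy-7,8,3',4'-tetramethoxyisoflavan (24)

## Structural features

Compound 24 is an isoflavan. Benzo ring A is fused along C4a–C8a to the saturated oxygen ring C (O1, C2, C3, C4), and aryl ring B is attached at C3 through the C3–C1' bond. C3 is the only stereocentre (S). It has no stereogenic neighbour to relay from, and it is configurationally safe once C2 is at the alcohol or ether oxidation level. Ring A is pentasubstituted with four oxygens in a row: O1 on C8a, methoxy on C8, methoxy on C7 and a free hydroxyl on C6, which leaves only C5–H. Ring B carries three oxygens in a row (2'-OH, 3'-OMe, 4'-OMe).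

The fragile groups are the two free phenols and the four methyl ethers. The C6 hydroxyl stands para to O1, so ring A is an easily oxidised hydroquinone monoether. The methyl ethers on C7 and C3' are squeezed between oxygen neighbours and are the first to be lost to Lewis acids. The real difficulty is therefore not the carbon skeleton but placing and distinguishing the ring A oxygens, because no cheap arene offers this differentiated 1,2,3,4-tetraoxygenated pattern next to a carbon substituent.

The key step uses the fact that C8a and C8 are adjacent, both bear oxygen, and lie beside the C7 methoxy group. A C8–C8a aryne made from a ring that has only the C6 and C7 oxygens can take up O1 at C8a, which closes ring C, and a boron-delivered oxygen at C8 in one operation.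

## Logic of the disconnections

**24 ⇒ 23.** The two O–C(isopropyl) bonds on O6 and O2' are the last to be cut in the forward sense.
- The phenols must be masked because they would consume base, quench the C8 anion and oxidise.
- A secondary alkyl ether is preferred to a benzyl ether, whose acidic benzylic hydrogens invite Wittig rearrangement under surplus amide.
- It is preferred to an acetal, which is a strong ortho director and would call the base to C5.
- It is preferred to a silyl ether, which could migrate from O2' to the C2 alkoxide.
- The demand on the forward step is to cleave secondary alkyl aryl ethers while four methyl ethers stay, two of them crowded.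

**23 ⇒ 22.** The O–CH3 bond on C8 is cut. Compound 22 has one free hydroxyl only, so the forward alkylation raises no selectivity question. The cut turns the C8 oxygen into a phenol, which is the retron for oxidation of a carbon–boron bond.

**22 ⇒ 17 (through 21, 20, 19, 18).** Two bonds on neighbouring carbons are cut together: C8–O (back to C8–B in 21 and C8–Li in 20) and O1–C8a.
- Both bonds converge on 19, whose triple bond lies between C8 and C8a. Compound 19 comes from 17 by loss of C8–H and the C8a bromine.
- Ring C and two of the four ring A oxygens disappear, so ring A of 17 has the oxygen pattern of a cheap aldehyde.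
- The forward step needs a single aryne, and bromine on C8a has only one ortho hydrogen.
- It needs oxygen to go to C8a and charge to C8, an aryl anion that outlives the liberated amine, and a base without alpha-hydrogens that adds slowly to arynes.

**17 ⇒ 16.** C2 is taken back from the alcohol to the acyl level and tied by a C2–N bond to the auxiliary part of 16. C3 thereby becomes the alpha-carbon of an imide and can be alkylated under auxiliary control. The forward reduction must not epimerise the acidic C3–H.

**16 ⇒ 14 + 6.** The C3–C4 bond is cut. This splits the molecule into two halves of similar size, one aromatic ring each, and it is the bond whose formation sets the only stereocentre. The forward step needs one enolate geometry (15), one open face, and the 4S configuration in 14 so that 2S results.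

**14 ⇒ 11 + 12.** The N–C(=O) bond is cut, which separates the recoverable chiral controller from the achiral ring B acid. The forward acylation must avoid ketene formation.

**11 ⇒ 10 ⇒ 8.** The C2–C3 bond is cut, a one-carbon homologation. The formyl carbon of 8 becomes C3 and the added carbon becomes C2. This reduces ring B to a benzaldehyde and asks for a homologation that tolerates an electron-rich, ortho-substituted aldehyde.

**8 ⇒ 7 + 2.** The O2'–C(isopropyl) bond is cut. Compound 7 already has the three ring B oxygens with only the right one free.

**6 ⇒ 5 ⇒ 4.** The benzylic C4–Br bond is cut and the oxidation level of C4 is adjusted. The electrophile is traced to an aldehyde, and the forward steps are routine.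

**4 ⇒ 3 ⇒ 1 + 2.** The C8a–Br bond and the O6–C(isopropyl) bond are cut. Alkylation must precede bromination, so that the alkoxy group on the future C6 directs bromine para to itself, onto the future C8a.

## Other disconnections considered

**Alternative 1:** The cut runs through C3–C1' and C4–C4a and leaves C2 to be added later. The key product is the (S)-1,2-diarylethyl boronic pinacol ester A1.

*Forward key step.* The ring B aryllithium A3 adds to vinylboronic pinacol ester A4. The ate complex then meets the arylpalladium species made from the ring A bromide A2 with Pd(OAc)2, a chiral ferrocenyl bisphosphine and NaOSO2CF3. Divalent palladium activates the vinyl group, ring B shifts from boron to the carbon that becomes C3, and reductive elimination joins C4 to C4a.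

*In favour.*
- Two C–C bonds and the stereocentre are made in one catalytic step, with no auxiliary.
- The reaction class is established, whereas step 11 is not. On precedent and on the way chirality is introduced this is the better plan.
- The benzyl ethers would leave by hydrogenolysis, a gentler finish than step 13, which is also better.

*Against.*
- A2 must already hold all four ring A oxygens with three different O-substituents plus bromine. The central problem of 24 is therefore pushed into a side sequence.
- Both aryl partners carry an ortho alkoxy group, a doubly hindered case in which rate and enantioselectivity cannot be assumed.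
- Bromide ion retards the metallate shift, hence the triflate salt.
- No ring closes. Homologation with chloromethyllithium (C2–C3), C–B oxidation, acetal removal, Mitsunobu closure of O1–C2 and hydrogenolysis must follow. That is five steps, against two after step 11.

*Comparison.* The alternative has better stereochemical economy and equal convergence. It makes poorer use of the structure of ring A and would probably need no fewer than the thirteen steps of the chosen route.

**Alternative 2:** The cut removes C3–C1' together with a temporary C4–O bond to the 2'-oxygen. The key product is the cis-fused pterocarpan A5.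

*Forward key step.* The 2H-chromene A6 and the iodophenol A7 react with Pd(OAc)2, a chiral phosphine–oxazoline ligand and Ag2CO3.
- A7 adds oxidatively to zerovalent palladium, and silver opens a coordination site.
- The aryl group is delivered to C3 with palladium on benzylic C4.
- The phenol oxygen then closes the dihydrofuran ring.
- Hydrogenolysis would cleave the benzylic C4–O bond and the benzyl ether and give 24 directly.

*In favour.*
- Only two steps lead from two fragments to 24, which is clearly better in step economy.
- No protecting group is needed on O2', which is better.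
- The neutral final step cannot touch methyl ethers, which is better than step 13.
- C3 is not involved in the hydrogenolysis.

*Against.*
- Asymmetric versions of this oxyarylation are scarcely developed.
- The enantio-determining insertion must distinguish the faces of a flat, electron-rich cyclic styrene with an aryl group that carries a free ortho hydroxyl.
- Beta-hydride elimination toward C2 competes.
- Silver is used in stoichiometric amount.
- A6 needs the complete ring A oxygen pattern before the chromene is even formed.

*Comparison.* In novelty risk the two plans are about equal. A shortfall here would cost optical purity, which is hard to repair. A shortfall in step 11 would cost only material, because C3 is already fixed. On the ring A problem the chosen plan is the stronger one.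

**Alternative 3:** The cut goes through C5–C6 (electrocyclisation) and C4a–C8a (carbonyl addition). The key product is hydroquinone A8.

*Forward key step.* The alkenyl bromide A11 is lithiated and added to dimethyl squarate A10 to give cyclobutenone A9. Thermolysis opens the four-membered ring to a dienylketene, whose 6π closure and tautomerisation build ring A. Desilylation, Mitsunobu closure of O1–C2 by the C8a hydroxyl (the only one that can reach C2) and hydrogenolysis would finish the synthesis.

*In favour.*
- Every step belongs to a known reaction type, which is better than step 11 on precedent.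
- The C7 and C8 methoxy groups arrive ready-made from A10.
- The C6 hydroxyl appears free and needs no mask, which is better.
- No selective dealkylation is needed, which is better than step 13.

*Against.*
- A8 is a very electron-rich hydroquinone that oxidises readily to the quinone.
- The free C6 hydroxyl may engage in intermolecular Mitsunobu etherification.
- Silyl protection and deprotection are added.
- C3 still has to come from the same auxiliary alkylation, now with a 2-bromoallyl electrophile, which is equal.
- Ring A is built on the chiral chain, so the route is fully linear.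

*Comparison.* The total step count is about equal. The longest linear sequence is about twelve against nine. The risk in the key step is lower, but convergence is lower and a sensitive intermediate must be handled late.

Key step: step 11

Remark on the chemistry: isoflavan atom labels (O1, C2–C8a, primed numbers for ring B) are used for the same atoms in open-chain precursors. Compounds 1, 2, 7 and 12 are taken to be purchasable. C3 is S from 16 to 24 because the ranking C2 substituent > C1' > C4 > H holds throughout.

## Route

Step 1
Reactants: 1 isovanillin (3-hydroxy-4-methoxybenzaldehyde); 2 2-bromopropane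
Product: 3 3-isopropoxy-4-methoxybenzaldehyde
Conditions: K2CO3, DMF, 70 °C
Reagents that add atoms: none
Why: Williamson ether synthesis on the only acidic OH; an excess of 2 compensates for competing elimination to propene.

Step 2
Reactants: 3 3-isopropoxy-4-methoxybenzaldehyde
Product: 4 2-bromo-5-isopropoxy-4-methoxybenzaldehyde
Conditions: Br2, NaOAc, AcOH, rt
Reagents that add atoms: bromine BrBr
Why: Electrophilic aromatic bromination; the methoxy group is tied up in conjugation with the para formyl group, so the isopropoxy group directs, and its para position (future C8a) is open while its free ortho position lies between two substituents. NaOAc buffers the HBr so that the ethers stay intact.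

Step 3
Reactants: 4 2-bromo-5-isopropoxy-4-methoxybenzaldehyde
Product: 5 (2-bromo-5-isopropoxy-4-methoxyphenyl)methanol
Conditions: NaBH4, MeOH, 0 °C
Reagents that add atoms: none
Why: Borohydride reduction of an aldehyde; the aryl bromide and the ethers are inert.

Step 4
Reactants: 5 (2-bromo-5-isopropoxy-4-methoxyphenyl)methanol
Product: 6 1-bromo-2-(bromomethyl)-4-isopropoxy-5-methoxybenzene
Conditions: PBr3, CH2Cl2, 0 °C
Reagents that add atoms: phosphorus tribromide BrP(Br)Br
Why: Substitution of an activated phosphite ester by bromide at a primary benzylic carbon; the electron-rich bromide should be used soon after an aqueous work-up.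

Step 5
Reactants: 7 2-hydroxy-3,4-dimethoxybenzaldehyde; 2 2-bromopropane
Product: 8 2-isopropoxy-3,4-dimethoxybenzaldehyde
Conditions: K2CO3, DMF, 80 °C
Reagents that add atoms: none
Why: Williamson ether synthesis; the hydrogen-bonded, flanked phenol needs the polar solvent, heat and an excess of 2, but no other site can be alkylated.

Step 6
Reactants: 8 2-isopropoxy-3,4-dimethoxybenzaldehyde
Product: 10 (2-isopropoxy-3,4-dimethoxyphenyl)acetonitrile, via N-(2-aryl-1-tosylvinyl)formamide 9 (not isolated)
Conditions: TosMIC, KOtBu, DME, −40 °C; then MeOH, reflux
Reagents that add atoms: tosylmethyl isocyanide (TosMIC) Cc1ccc(cc1)S(=O)(=O)C[N+]#[C-]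
Why: Van Leusen reductive cyanation in its aldehyde variant: the TosMIC anion adds to the aldehyde, the oxazoline so formed opens to 9, and methanolysis removes the formyl group and expels sulfinate, leaving the nitrile carbon as the future C2. Holding the first stage cold and adding methanol only afterwards suppresses the oxazole pathway.

Step 7
Reactants: 10 (2-isopropoxy-3,4-dimethoxyphenyl)acetonitrile
Product: 11 (2-isopropoxy-3,4-dimethoxyphenyl)acetic acid
Conditions: KOH, EtOH–H2O, reflux; then aq. HCl
Reagents that add atoms: potassium hydroxide [K+].[OH-]; water O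
Why: Basic nitrile hydrolysis; aryl alkyl ethers are stable to hydroxide and no stereocentre is present yet.

Step 8
Reactants: 11 (2-isopropoxy-3,4-dimethoxyphenyl)acetic acid; 12 (4S)-4-benzyl-1,3-oxazolidin-2-one
Product: 14 (4S)-4-benzyl-3-[(2-isopropoxy-3,4-dimethoxyphenyl)acetyl]-1,3-oxazolidin-2-one, via mixed pivalic anhydride 13 (not isolated)
Conditions: t-BuCOCl, Et3N, THF, −20 °C; then 12, LiCl, −20 °C → rt
Reagents that add atoms: pivaloyl chloride CC(C)(C)C(=O)Cl (its atoms stay in 13 only)
Why: Mixed-anhydride N-acylation of an oxazolidinone promoted by LiCl and Et3N; 12 attacks the unhindered arylacetyl carbonyl of 13, and the mild base avoids the ketene formation to which arylacetyl chlorides are prone.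

Step 9
Reactants: 14 (4S)-4-benzyl-3-[(2-isopropoxy-3,4-dimethoxyphenyl)acetyl]-1,3-oxazolidin-2-one; 6 1-bromo-2-(bromomethyl)-4-isopropoxy-5-methoxybenzene
Product: 16 (4S)-4-benzyl-3-[(2S)-3-(2-bromo-5-isopropoxy-4-methoxyphenyl)-2-(2-isopropoxy-3,4-dimethoxyphenyl)propanoyl]-1,3-oxazolidin-2-one, via sodium Z-enolate 15 (not isolated)
Conditions: NaN(SiMe3)2, THF, −78 °C; 6, −78 → −30 °C; AcOH quench at −30 °C
Reagents that add atoms: sodium bis(trimethylsilyl)amide [Na+].C[Si](C)(C)[N-][Si](C)(C)C (sodium in 15 only)
Why: Evans asymmetric alkylation forms C3–C4: the chelated Z-enolate 15 is planar, the benzyl group on C4 of the auxiliary covers one face, and 6 enters from the other, which with the 4S auxiliary gives 2S (the future 3S). The cold acidic quench protects the doubly activated C3–H from proton exchange.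

Step 10
Reactants: 16 (4S)-4-benzyl-3-[(2S)-3-(2-bromo-5-isopropoxy-4-methoxyphenyl)-2-(2-isopropoxy-3,4-dimethoxyphenyl)propanoyl]-1,3-oxazolidin-2-one
Product: 17 (2S)-3-(2-bromo-5-isopropoxy-4-methoxyphenyl)-2-(2-isopropoxy-3,4-dimethoxyphenyl)propan-1-ol
Conditions: LiBH4, MeOH (1 equiv), Et2O–THF, 0 °C
Reagents that add atoms: none
Why: Reductive removal of the oxazolidinone at the exocyclic carbonyl with LiBH4; the medium is hardly basic, so C3 keeps its configuration, and the aryl bromide and ethers are untouched while 12 is recovered.

Step 11
Reactants: 17 (2S)-3-(2-bromo-5-isopropoxy-4-methoxyphenyl)-2-(2-isopropoxy-3,4-dimethoxyphenyl)propan-1-ol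
Product: 22 (3S)-8-hydroxy-6,2'-diisopropoxy-7,3',4'-trimethoxyisoflavan, via C8-lithiated bromoarene alkoxide 18 (not isolated), via C8–C8a aryne alkoxide 19 (not isolated), via C8 aryllithium 20 (not isolated), via lithium aryltrimethoxyborate 21 (not isolated)
Conditions: 17 added to lithium 2,2,6,6-tetramethylpiperidide (3.5 equiv, from the amine and n-BuLi), THF, −78 → 0 °C; B(OMe)3 (5 equiv), −78 °C → rt; AcOH, 30% H2O2, 0 °C → rt
Reagents that add atoms: lithium 2,2,6,6-tetramethylpiperidide [Li+].CC1(C)CCCC(C)(C)[N-]1 (lithium in 18–21 only); trimethyl borate COB(OC)OC (atoms in 21 only); hydrogen peroxide OO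
Why: Proposed new method: the first equivalent of the amide makes the C2 lithium alkoxide and the second removes C8–H, the only hydrogen beside bromine and the most acidic ring proton because bromine and the C7 methoxy group flank it, giving 18, which loses LiBr on warming so that 19 is the only aryne possible. The alkoxide then adds to C8a in a 6-exo-dig closure of ring C (new bond O1–C8a, with C8 outside the new ring). Regiocontrol is secured twice: the C7 methoxy group polarises the strained triple bond so that a nucleophile attacks the remote carbon C8a and the charge develops on C8 next to oxygen, and the three-carbon tether on C4a can reach C8a only. Aryllithium 20 lies between O1 and the C7 methoxy group, is estimated to be about two pK units less basic than the amide, and should therefore not be drained by the liberated amine, the surplus base restoring whatever is protonated during the hold at 0 °C. B(OMe)3 at −78 °C converts 20 into 21, and H2O2 in AcOH triggers the 1,2-shift of C8 from boron to oxygen, which places the new C8–O bond of 22 exactly at the metalated carbon. The closest known reaction types are chroman formation by intramolecular alkoxide capture of arynes, anionic aryne cyclisations whose aryllithium is quenched with an electrophile, and metalation–borylation–oxidation of 1,3-dialkoxyarenes; joining them into one oxy-borylation is what is new. No stereocentre is formed, and C3 is safe because its hydrogen is far less acidic than any position the amide attacks. The chemoselectivity needed (ring closure faster than amide addition or hydride transfer to 19, no lithiation at C5 or C5') rests on the bulk and the missing alpha-hydrogens of the amide, on the intramolecular nucleophile, on isopropyl ethers being poor directing groups, and on the cold borate quench.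

Step 12
Reactants: 22 (3S)-8-hydroxy-6,2'-diisopropoxy-7,3',4'-trimethoxyisoflavan
Product: 23 (3S)-6,2'-diisopropoxy-7,8,3',4'-tetramethoxyisoflavan
Conditions: MeI, K2CO3, DMF, rt
Reagents that add atoms: iodomethane CI
Why: Williamson methylation of the only free hydroxyl; the small electrophile copes with the two flanking oxygens, and early capping protects the oxidation-prone phenol.

Step 13
Reactants: 23 (3S)-6,2'-diisopropoxy-7,8,3',4'-tetramethoxyisoflavan
Product: 24 (3S)-6,2'-dihydroxy-7,8,3',4'-tetramethoxyisoflavan (target)
Conditions: BCl3 (3 equiv), CH2Cl2, −78 → 0 °C; then H2O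
Reagents that add atoms: none
Why: Lewis-acid dealkylation: boron binds the ether oxygen and the secondary alkyl group departs to chloride through a cation-like transition state that a methyl group cannot match; selective cleavage of aryl isopropyl ethers standing next to methoxy groups with BCl3 or AlCl3 is a known reaction type. Low temperature and a small excess should spare the crowded C7 and C3' methyl ethers, and C3 is not involved.

## Compound list

1 | isovanillin (3-hydroxy-4-methoxybenzaldehyde) | COc1ccc(C=O)cc1O | starting material
2 | 2-bromopropane | CC(C)Br | starting material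
3 | 3-isopropoxy-4-methoxybenzaldehyde | CC(C)Oc1cc(C=O)ccc1OC | intermediate
4 | 2-bromo-5-isopropoxy-4-methoxybenzaldehyde | CC(C)Oc1cc(C=O)c(Br)cc1OC | intermediate
5 | (2-bromo-5-isopropoxy-4-methoxyphenyl)methanol | CC(C)Oc1cc(CO)c(Br)cc1OC | intermediate
6 | 1-bromo-2-(bromomethyl)-4-isopropoxy-5-methoxybenzene | CC(C)Oc1cc(CBr)c(Br)cc1OC | intermediate
7 | 2-hydroxy-3,4-dimethoxybenzaldehyde | COc1ccc(C=O)c(O)c1OC | starting material
8 | 2-isopropoxy-3,4-dimethoxybenzaldehyde | COc1ccc(C=O)c(OC(C)C)c1OC | intermediate
9 | N-[2-(2-isopropoxy-3,4-dimethoxyphenyl)-1-tosylethenyl]formamide (potassium salt in the flask; alkene geometry not controlled and without consequence) | COc1ccc(C=C(NC=O)S(=O)(=O)c2ccc(C)cc2)c(OC(C)C)c1OC | intermediate (not isolated)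
10 | (2-isopropoxy-3,4-dimethoxyphenyl)acetonitrile | COc1ccc(CC#N)c(OC(C)C)c1OC | intermediate
11 | (2-isopropoxy-3,4-dimethoxyphenyl)acetic acid | COc1ccc(CC(=O)O)c(OC(C)C)c1OC | intermediate
12 | (4S)-4-benzyl-1,3-oxazolidin-2-one | O=C1N[C@@H](Cc2ccccc2)CO1 | starting material
13 | (2-isopropoxy-3,4-dimethoxyphenyl)acetic pivalic anhydride | COc1ccc(CC(=O)OC(=O)C(C)(C)C)c(OC(C)C)c1OC | intermediate (not isolated)
14 | (4S)-4-benzyl-3-[(2-isopropoxy-3,4-dimethoxyphenyl)acetyl]-1,3-oxazolidin-2-one | COc1ccc(CC(=O)N2[C@@H](Cc3ccccc3)COC2=O)c(OC(C)C)c1OC | intermediate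
15 | sodium (Z)-enolate of 14 | [Na+].[O-]/C(=C\c1ccc(OC)c(OC)c1OC(C)C)N1[C@@H](Cc2ccccc2)COC1=O | intermediate (not isolated)
16 | (4S)-4-benzyl-3-[(2S)-3-(2-bromo-5-isopropoxy-4-methoxyphenyl)-2-(2-isopropoxy-3,4-dimethoxyphenyl)propanoyl]-1,3-oxazolidin-2-one | COc1ccc([C@H](Cc2cc(OC(C)C)c(OC)cc2Br)C(=O)N2[C@@H](Cc3ccccc3)COC2=O)c(OC(C)C)c1OC | intermediate
17 | (2S)-3-(2-bromo-5-isopropoxy-4-methoxyphenyl)-2-(2-isopropoxy-3,4-dimethoxyphenyl)propan-1-ol | COc1ccc([C@H](Cc2cc(OC(C)C)c(OC)cc2Br)CO)c(OC(C)C)c1OC | intermediate
18 | lithium (2S)-3-(2-bromo-3-lithio-5-isopropoxy-4-methoxyphenyl)-2-(2-isopropoxy-3,4-dimethoxyphenyl)propan-1-olate | COc1ccc([C@H](Cc2cc(OC(C)C)c(OC)c([Li])c2Br)C[O-])c(OC(C)C)c1OC.[Li+] | intermediate (not isolated)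
19 | lithium (2S)-3-(2,3-didehydro-5-isopropoxy-4-methoxyphenyl)-2-(2-isopropoxy-3,4-dimethoxyphenyl)propan-1-olate (C8–C8a aryne) | COc1ccc([C@H](CC2=CC(OC(C)C)=C(OC)C#C2)C[O-])c(OC(C)C)c1OC.[Li+] | intermediate (not isolated)
20 | (3S)-8-lithio-6,2'-diisopropoxy-7,3',4'-trimethoxyisoflavan | COc1ccc([C@H]2COc3c(cc(OC(C)C)c(OC)c3[Li])C2)c(OC(C)C)c1OC | intermediate (not isolated)
21 | lithium [(3S)-6,2'-diisopropoxy-7,3',4'-trimethoxyisoflavan-8-yl]trimethoxyborate | COc1ccc([C@H]2COc3c(cc(OC(C)C)c(OC)c3[B-](OC)(OC)OC)C2)c(OC(C)C)c1OC.[Li+] | intermediate (not isolated)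
22 | (3S)-8-hydroxy-6,2'-diisopropoxy-7,3',4'-trimethoxyisoflavan | COc1ccc([C@H]2COc3c(cc(OC(C)C)c(OC)c3O)C2)c(OC(C)C)c1OC | intermediate
23 | (3S)-6,2'-diisopropoxy-7,8,3',4'-tetramethoxyisoflavan | COc1ccc([C@H]2COc3c(cc(OC(C)C)c(OC)c3OC)C2)c(OC(C)C)c1OC | intermediate
24 | (3S)-6,2'-dihydroxy-7,8,3',4'-tetramethoxyisoflavan | COc1ccc([C@H]2COc3c(cc(O)c(OC)c3OC)C2)c(O)c1OC | target

## Step count and least certain steps

Total step count: 13. Longest linear sequence: 9 steps (steps 1–4 followed by 9–13, or steps 5–8 followed by 9–13).

**Step 11 (key step).**

*What may go wrong.*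
- The aggregated lithium alkoxide may add too slowly, so that amide addition to the aryne or hydride transfer from the C2–H bonds of the alkoxide takes over.
- The C8 anion may be protonated by the liberated amine and not be re-metalated, so that ring C closes without oxygenation.
- Surplus base may metalate C5' during the borate quench and cause a second borylation.
- The 2,6-dialkoxyaryl borate may protodeboronate before the peroxide acts.

*Fallback (known chemistry, one step longer).*
- It sets out from 17.
- An intramolecular Buchwald–Hartwig etherification closes O1–C8a and gives (3S)-6,2'-diisopropoxy-7,3',4'-trimethoxyisoflavan F1. Conditions: Pd(OAc)2, 2-(di-tert-butylphosphino)-1,1'-binaphthyl, Cs2CO3, toluene, 70 °C.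
- Directed ortho-metalation of F1 with n-BuLi and TMEDA in THF at 0 °C takes place at C8, between O1 and the C7 methoxy group. This produces the same aryllithium 20.
- B(OMe)3 and then H2O2 lead through 21 back to the route at 22.

**Step 13.**

*What may go wrong.* Once an aryloxyboron group sits next to the C7 or C3' methyl ether, chelation-assisted loss of that crowded methyl group may set in. The departing isopropyl cation may also alkylate the electron-rich rings.

*Fallback.* The Lewis acid step is moved forward to 17, where ring A has only two oxygens, and the end of the synthesis becomes an acetal hydrolysis.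
- From 17, BCl3 (CH2Cl2, −78 → 0 °C) would give (2S)-3-(2-bromo-5-hydroxy-4-methoxyphenyl)-2-(2-hydroxy-3,4-dimethoxyphenyl)propan-1-ol F2.
- MOMCl and K2CO3 in acetone alkylate only the two phenoxides and give the bis(methoxymethyl) ether F3.
- The conditions of step 11 would carry F3 through the C8-lithiated bromoarene alkoxide F4, the aryne alkoxide F5, the C8 aryllithium F6 and the lithium aryltrimethoxyborate F7 to the C8 phenol F8.
- MeI and K2CO3 give the C8 methyl ether F9.
- HCl in MeOH at 40 °C removes both acetals without any action on methyl ethers and rejoins the route at 24.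
- The price is two more steps and a better ortho director beside C5, so the excess of amide would have to be trimmed.

**Step 9.**

*What may go wrong.*
- Both partners carry ortho substituents, so alkylation may be slow.
- During a long reaction, proton exchange between product and enolate may erode the configuration at C3.
- The enolate may decay by expulsion of the auxiliary on warming.

*Fallback.* This is a catalytic route to the stereocentre, setting out from 11 and 4. Steps 3, 4, 8, 9 and 10 then fall away.
- Perkin condensation (Ac2O, Et3N, 100 °C) gives (E)-3-(2-bromo-5-isopropoxy-4-methoxyphenyl)-2-(2-isopropoxy-3,4-dimethoxyphenyl)acrylic acid F10.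
- Asymmetric hydrogenation of this alpha-aryl cinnamic acid gives (2S)-3-(2-bromo-5-isopropoxy-4-methoxyphenyl)-2-(2-isopropoxy-3,4-dimethoxyphenyl)propanoic acid F11. Conditions: H2, Et3N, MeOH, with [Ir(cod)(L*)][B(C6H3(CF3)2)4], where L* is a chiral spiro phosphine–oxazoline, or with Ru(OAc)2(BINAP). The ligand antipode is chosen to deliver 2S.
- BH3·THF reduces F11 and rejoins the route at 17.

**Step 6.**

*What may go wrong.* Addition of the TosMIC anion to the hindered, electron-rich aldehyde may be incomplete. The oxazoline may also lose sulfinate early, which diverts material into oxazole formation.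

*Fallback.* It sets out from 8.
- Wittig methoxymethylenation ((methoxymethyl)triphenylphosphonium chloride, KOtBu, THF, 0 °C) gives 2-isopropoxy-3,4-dimethoxy-1-(2-methoxyethenyl)benzene F12.
- Aqueous HCl in THF unmasks (2-isopropoxy-3,4-dimethoxyphenyl)acetaldehyde F13.
- Pinnick oxidation (NaClO2, NaH2PO4, 2-methyl-2-butene, t-BuOH–H2O) rejoins the route at 11, replacing steps 6 and 7 by three steps.

## Further compounds

F1 | step 11 | (3S)-6,2'-diisopropoxy-7,3',4'-trimethoxyisoflavan | COc1ccc([C@H]2COc3cc(OC)c(OC(C)C)cc3C2)c(OC(C)C)c1OC
F2 | step 13 | (2S)-3-(2-bromo-5-hydroxy-4-methoxyphenyl)-2-(2-hydroxy-3,4-dimethoxyphenyl)propan-1-ol | COc1ccc([C@H](Cc2cc(O)c(OC)cc2Br)CO)c(O)c1OC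
F3 | step 13 | (2S)-3-[2-bromo-4-methoxy-5-(methoxymethoxy)phenyl]-2-[3,4-dimethoxy-2-(methoxymethoxy)phenyl]propan-1-ol | COc1ccc([C@H](Cc2cc(OCOC)c(OC)cc2Br)CO)c(OCOC)c1OC
F4 | step 13 | lithium (2S)-3-[2-bromo-3-lithio-4-methoxy-5-(methoxymethoxy)phenyl]-2-[3,4-dimethoxy-2-(methoxymethoxy)phenyl]propan-1-olate | COc1ccc([C@H](Cc2cc(OCOC)c(OC)c([Li])c2Br)C[O-])c(OCOC)c1OC.[Li+]
F5 | step 13 | lithium (2S)-3-[2,3-didehydro-4-methoxy-5-(methoxymethoxy)phenyl]-2-[3,4-dimethoxy-2-(methoxymethoxy)phenyl]propan-1-olate | COc1ccc([C@H](CC2=CC(OCOC)=C(OC)C#C2)C[O-])c(OCOC)c1OC.[Li+]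
F6 | step 13 | (3S)-8-lithio-7,3',4'-trimethoxy-6,2'-bis(methoxymethoxy)isoflavan | COc1ccc([C@H]2COc3c(cc(OCOC)c(OC)c3[Li])C2)c(OCOC)c1OC
F7 | step 13 | lithium [(3S)-7,3',4'-trimethoxy-6,2'-bis(methoxymethoxy)isoflavan-8-yl]trimethoxyborate | COc1ccc([C@H]2COc3c(cc(OCOC)c(OC)c3[B-](OC)(OC)OC)C2)c(OCOC)c1OC.[Li+]
F8 | step 13 | (3S)-8-hydroxy-7,3',4'-trimethoxy-6,2'-bis(methoxymethoxy)isoflavan | COc1ccc([C@H]2COc3c(cc(OCOC)c(OC)c3O)C2)c(OCOC)c1OC
F9 | step 13 | (3S)-7,8,3',4'-tetramethoxy-6,2'-bis(methoxymethoxy)isoflavan | COc1ccc([C@H]2COc3c(cc(OCOC)c(OC)c3OC)C2)c(OCOC)c1OC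
F10 | step 9 | (E)-3-(2-bromo-5-isopropoxy-4-methoxyphenyl)-2-(2-isopropoxy-3,4-dimethoxyphenyl)acrylic acid | OC(=O)/C(=C/c1cc(OC(C)C)c(OC)cc1Br)c1ccc(OC)c(OC)c1OC(C)C
F11 | step 9 | (2S)-3-(2-bromo-5-isopropoxy-4-methoxyphenyl)-2-(2-isopropoxy-3,4-dimethoxyphenyl)propanoic acid | COc1ccc([C@H](Cc2cc(OC(C)C)c(OC)cc2Br)C(=O)O)c(OC(C)C)c1OC
F12 | step 6 | 2-isopropoxy-3,4-dimethoxy-1-(2-methoxyethenyl)benzene (E/Z mixture) | COC=Cc1ccc(OC)c(OC)c1OC(C)C
F13 | step 6 | (2-isopropoxy-3,4-dimethoxyphenyl)acetaldehyde | O=CCc1ccc(OC)c(OC)c1OC(C)C
A1 | alternative 1 | (S)-2-[2-(5-benzyloxy-3,4-dimethoxy-2-(methoxymethoxy)phenyl)-1-(2-benzyloxy-3,4-dimethoxyphenyl)ethyl]-4,4,5,5-tetramethyl-1,3,2-dioxaborolane | COc1ccc([C@H](Cc2cc(OCc3ccccc3)c(OC)c(OC)c2OCOC)B2OC(C)(C)C(C)(C)O2)c(OCc2ccccc2)c1OC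
A2 | alternative 1 | 1-benzyloxy-5-bromo-2,3-dimethoxy-4-(methoxymethoxy)benzene | Brc1cc(OCc2ccccc2)c(OC)c(OC)c1OCOC
A3 | alternative 1 | (2-benzyloxy-3,4-dimethoxyphenyl)lithium | COc1ccc([Li])c(OCc2ccccc2)c1OC
A4 | alternative 1 | vinylboronic acid pinacol ester | C=CB1OC(C)(C)C(C)(C)O1
A5 | alternative 2 | (6aS,11aS)-2-benzyloxy-3,4,9,10-tetramethoxypterocarpan (cis-fused) | COc1ccc2c(c1OC)O[C@@H]3c4cc(OCc5ccccc5)c(OC)c(OC)c4OC[C@H]23
A6 | alternative 2 | 6-benzyloxy-7,8-dimethoxy-2H-chromene | COc1c(OCc2ccccc2)cc2C=CCOc2c1OC
A7 | alternative 2 | 6-iodo-2,3-dimethoxyphenol | COc1ccc(I)c(O)c1OC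
A8 | alternative 3 | (S)-5-[2-(2-benzyloxy-3,4-dimethoxyphenyl)-3-(tert-butyldimethylsilyloxy)propyl]-2,3-dimethoxybenzene-1,4-diol | COc1ccc([C@H](Cc2cc(O)c(OC)c(OC)c2O)CO[Si](C)(C)C(C)(C)C)c(OCc2ccccc2)c1OC
A9 | alternative 3 | 4-[(4S)-4-(2-benzyloxy-3,4-dimethoxyphenyl)-5-(tert-butyldimethylsilyloxy)pent-1-en-2-yl]-4-hydroxy-2,3-dimethoxycyclobut-2-en-1-one (both carbinol epimers) | COc1ccc([C@H](CC(=C)C2(O)C(OC)=C(OC)C2=O)CO[Si](C)(C)C(C)(C)C)c(OCc2ccccc2)c1OC
A10 | alternative 3 | dimethyl squarate (3,4-dimethoxycyclobut-3-ene-1,2-dione) | COC1=C(OC)C(=O)C1=O
A11 | alternative 3 | (S)-[2-(2-benzyloxy-3,4-dimethoxyphenyl)-4-bromopent-4-enyloxy](tert-butyl)dimethylsilane | COc1ccc([C@H](CC(Br)=C)CO[Si](C)(C)C(C)(C)C)c(OCc2ccccc2)c1OC
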